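**Plan**

- Retrosynthesis, naphthalene carbons primed: the C2'–CH3 bond is cut first (methyl from chloride). Then C2' itself is excised by cutting C1'–C2' and C2'–C3', which leaves a 1-methoxy-3-aryl-1H-indene.
- Enabling feature: C2', the methyl-bearing ortho carbon beside the axis, lies between C1' and C3'. Without it the naphthalene ring is the five-membered ring of an indene, and the crowded biaryl bond becomes an aryl–alkenyl bond at a far less hindered carbon.
- Further cuts: the isoquinoline C7–indene C3 bond (Negishi coupling), then the pyridine ring of the isoquinoline (C4–C4a and N–C3, oxime/propyne annulation).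
- Forward order: the isoquinoline pyridine ring is closed first; the bromoindene is made separately from 7-methoxy-1-indanone, whose ketone and methoxy group become the peri 4',5'-dimethoxy pattern. The halves are joined, the five-membered ring is expanded to the second naphthalene ring, and the methyl group comes last.
- Stereochemistry: the target has no stereocentre. The racemic indene C1 centre is erased on aromatisation and the biaryl axis forms as the racemate.

Key step: step 9

Remark: the target SMILES fixes no configuration at the biaryl axis, so the compound is planned as the racemate and the atropisomers are not separated.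

**Route**

Step 1
Reactants: 1 1-(3-bromo-2-hydroxyphenyl)ethanone
Product: 2 1-(3-bromo-2-methoxyphenyl)ethanone
Conditions: MeI, K2CO3, acetone, 56 °C
Reagents that add atoms: iodomethane, CI
Why: Williamson ether synthesis, in which the phenoxide formed by K2CO3 is methylated by SN2 attack on MeI and no other acidic or nucleophilic site competes.

Step 2
Reactants: 2 1-(3-bromo-2-methoxyphenyl)ethanone
Product: 3 (E)-1-(3-bromo-2-methoxyphenyl)ethanone oxime
Conditions: NH2OH·HCl, NaOAc, EtOH/H2O, 80 °C
Reagents that add atoms: hydroxylamine hydrochloride, Cl.NO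
Why: Oxime condensation of an aryl methyl ketone, expected to favour the E isomer (hydroxyl anti to the aryl group), and any Z isomer can be carried on because the geometry should equilibrate under the Lewis-acidic conditions of step 4.

Step 3
Reactants: 3 (E)-1-(3-bromo-2-methoxyphenyl)ethanone oxime
Product: 4 (E)-1-(3-bromo-2-methoxyphenyl)ethanone O-acetyl oxime
Conditions: Ac2O, pyridine, DMAP (cat.), CH2Cl2, 0 °C to rt
Reagents that add atoms: acetic anhydride, CC(=O)OC(C)=O
Why: O-acylation of the oxime turns the N–O bond into the internal oxidant needed for the redox-neutral annulation.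

Step 4
Reactants: 4 (E)-1-(3-bromo-2-methoxyphenyl)ethanone O-acetyl oxime; 5 propyne
Product: 6 7-bromo-8-methoxy-1,3-dimethylisoquinoline
Conditions: [Cp*Co(CO)I2] (10 mol %), AgSbF6 (20 mol %), KOAc (20 mol %), propyne (3 equiv), ClCH2CH2Cl, 120 °C, sealed tube
Reagents that add atoms: none
Why: Trivalent-cobalt-catalysed oxime-directed C–H activation/alkyne annulation with N–O cleavage, in which the only free ortho C–H (C6 of the arene) is metalated, the terminal alkyne inserts with its CH carbon bonded to the arene so that the methyl-bearing carbon closes onto nitrogen (3-methyl, 4-H), and the aryl bromide is left untouched.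

Step 5
Reactants: 7 7-methoxy-2,3-dihydro-1H-inden-1-one
Product: 9 3-bromo-7-methoxy-1H-inden-1-one, via 3,3-dibromo-7-methoxyindan-1-one 8 (not isolated)
Conditions: NBS (2.1 equiv), AIBN (cat.), PhCF3, 85 °C; then Et3N, 0 °C
Reagents that add atoms: N-bromosuccinimide, O=C1CCC(=O)N1Br
Why: Twofold Wohl–Ziegler bromination at the benzylic C3 position followed by E1cB loss of HBr through the ketone enolate, the established way from 1-indanones to 3-bromoindenones, with the arene protected from ring bromination by the attached carbonyl group.

Step 6
Reactants: 9 3-bromo-7-methoxy-1H-inden-1-one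
Product: 10 3-bromo-7-methoxy-1H-inden-1-ol (racemic)
Conditions: NaBH4, CeCl3·7H2O, MeOH, −20 °C
Reagents that add atoms: none
Why: Luche reduction, which delivers hydride 1,2 to the β-bromo enone and so avoids conjugate addition–elimination at the bromine-bearing carbon; the new carbinol centre is racemic and is destroyed in step 9.

Step 7
Reactants: 10 3-bromo-7-methoxy-1H-inden-1-ol (racemic)
Product: 11 3-bromo-1,7-dimethoxy-1H-indene (racemic)
Conditions: MeOTf, 2,6-di-tert-butyl-4-methylpyridine, CH2Cl2, 0 °C to rt
Reagents that add atoms: methyl trifluoromethanesulfonate, COS(=O)(=O)C(F)(F)F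
Why: O-alkylation of a secondary alcohol with methyl triflate and a hindered, non-nucleophilic pyridine, chosen because alkoxide or amine bases would promote the 1,3-prototropic shift of the indene, and carried out before the isoquinoline nitrogen is present.

Step 8
Reactants: 6 7-bromo-8-methoxy-1,3-dimethylisoquinoline; 11 3-bromo-1,7-dimethoxy-1H-indene (racemic)
Product: 14 1,7-dimethoxy-3-(8-methoxy-1,3-dimethylisoquinolin-7-yl)-1H-indene (racemic), via (8-methoxy-1,3-dimethylisoquinolin-7-yl)lithium 12 (not isolated), via (8-methoxy-1,3-dimethylisoquinolin-7-yl)zinc chloride 13 (not isolated)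
Conditions: n-BuLi, THF, −78 °C, 10 min; ZnCl2, −78 °C to rt; then 11, Pd2(dba)3 (2.5 mol %), SPhos (10 mol %), THF, 50 °C
Reagents that add atoms: none
Why: Bromine–lithium exchange (faster at −78 °C than deprotonation of the C1 methyl group), immediate transmetalation to the non-basic arylzinc and Negishi coupling with the alkenyl bromide join the halves without any base that could move the indene double bond, and the allylic methyl ether is inert to zerovalent palladium.

Step 9
Reactants: 14 1,7-dimethoxy-3-(8-methoxy-1,3-dimethylisoquinolin-7-yl)-1H-indene (racemic); 15 sodium trichloroacetate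
Product: 17 7-(2-chloro-4,5-dimethoxynaphthalen-1-yl)-8-methoxy-1,3-dimethylisoquinoline, via dichlorocyclopropane adduct 16 (not isolated)
Conditions: Cl3CCO2Na (4 equiv, in portions), DME, 85 °C; then PhMe, 110 °C
Reagents that add atoms: none
Why: Thermal decarboxylation of 15 gives CCl3−, which loses chloride to singlet dichlorocarbene under essentially neutral conditions, and the electrophilic carbene adds in a concerted [2+1] cheletropic step to the electron-rich, styrene-type C2=C3 bond of 14 to give the gem-dichlorocyclopropane 16. The strained bicyclo[3.1.0] unit then undergoes the two-electron disrotatory electrocyclic opening of a cyclopropyl to an allyl cation, driven by departure of the endo chloride and by the doubly benzylic character of the cation at C1', so the old C2–C3 bond breaks and the inserted carbon ends up bonded to C1' and C3'. Loss of the proton from the methoxy-bearing carbon (C4') aromatises the ring, keeps the C4' methoxy group and leaves chlorine on C2'; this is the dihalocarbene ring expansion of indenes to 2-halonaphthalenes. The new six-membered ring (C1'–C2'–C3'–C4'–C4a'–C8a') is therefore closed by ring expansion (cyclopropanation, then electrocyclic opening of the shared bond) and not by cyclisation of a chain. The three stereocentres of 16 are transient and are all erased on aromatisation, so no element of control is needed, and the biaryl axis forms as the racemate. The selectivity needed is regiochemical (chlorine at C2', not C3'), which requires the double bond to stay between C2 and C3 until the carbene arrives; the base-free carbene source, the absence of any amine stronger than the hindered isoquinoline and the high barrier of a thermal 1,5-hydrogen shift through an isoindene secure this.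

Step 10
Reactants: 17 7-(2-chloro-4,5-dimethoxynaphthalen-1-yl)-8-methoxy-1,3-dimethylisoquinoline
Product: 18 7-(4,5-dimethoxy-2-methylnaphthalen-1-yl)-8-methoxy-1,3-dimethylisoquinoline (racemic axis)
Conditions: (MeBO)3, Pd(OAc)2 (5 mol %), SPhos (10 mol %), K3PO4, PhMe/H2O, 100 °C
Reagents that add atoms: trimethylboroxine, CB1OB(C)OB(C)O1
Why: Suzuki–Miyaura methylation, in which the electron-rich biarylphosphine makes oxidative addition into the hindered aryl chloride feasible and the methyl group is transferred from boron with no other reactive site in the molecule.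

**Compound list**

1 | 1-(3-bromo-2-hydroxyphenyl)ethanone | CC(=O)c1cccc(Br)c1O | starting material
2 | 1-(3-bromo-2-methoxyphenyl)ethanone | CC(=O)c1cccc(Br)c1OC | intermediate
3 | (E)-1-(3-bromo-2-methoxyphenyl)ethanone oxime | C/C(=N\O)c1cccc(Br)c1OC | intermediate
4 | (E)-1-(3-bromo-2-methoxyphenyl)ethanone O-acetyl oxime | C/C(=N\OC(C)=O)c1cccc(Br)c1OC | intermediate
5 | propyne | CC#C | starting material
6 | 7-bromo-8-methoxy-1,3-dimethylisoquinoline | COc1c(Br)ccc2cc(C)nc(C)c12 | intermediate
7 | 7-methoxy-2,3-dihydro-1H-inden-1-one (7-methoxy-1-indanone) | COc1cccc2c1C(=O)CC2 | starting material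
8 | 3,3-dibromo-7-methoxy-2,3-dihydro-1H-inden-1-one (not isolated) | COc1cccc2c1C(=O)CC2(Br)Br | intermediate
9 | 3-bromo-7-methoxy-1H-inden-1-one | COc1cccc2c1C(=O)C=C2Br | intermediate
10 | 3-bromo-7-methoxy-1H-inden-1-ol (racemic) | COc1cccc2c1C(O)C=C2Br | intermediate
11 | 3-bromo-1,7-dimethoxy-1H-indene (racemic) | COc1cccc2c1C(OC)C=C2Br | intermediate
12 | (8-methoxy-1,3-dimethylisoquinolin-7-yl)lithium (not isolated) | [Li]c1ccc2cc(C)nc(C)c2c1OC | intermediate
13 | (8-methoxy-1,3-dimethylisoquinolin-7-yl)zinc chloride (not isolated) | Cl[Zn]c1ccc2cc(C)nc(C)c2c1OC | intermediate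
14 | 1,7-dimethoxy-3-(8-methoxy-1,3-dimethylisoquinolin-7-yl)-1H-indene (racemic) | COC1C=C(c2ccc3cc(C)nc(C)c3c2OC)c2cccc(OC)c21 | intermediate
15 | sodium trichloroacetate | [Na+].[O-]C(=O)C(Cl)(Cl)Cl | starting material
16 | 7-(1,1-dichloro-5,6-dimethoxy-1,1a,6,6a-tetrahydrocyclopropa[a]inden-1a-yl)-8-methoxy-1,3-dimethylisoquinoline (racemic, diastereomer mixture, not isolated) | COC1C2C(Cl)(Cl)C2(c2ccc3cc(C)nc(C)c3c2OC)c2cccc(OC)c21 | intermediate
17 | 7-(2-chloro-4,5-dimethoxynaphthalen-1-yl)-8-methoxy-1,3-dimethylisoquinoline (racemic axis) | COc1c(-c2c(Cl)cc(OC)c3c(OC)cccc23)ccc2cc(C)nc(C)c12 | intermediate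
18 | 7-(4,5-dimethoxy-2-methylnaphthalen-1-yl)-8-methoxy-1,3-dimethylisoquinoline (racemic axis) | COc1c(-c2c(C)cc(OC)c3c(OC)cccc23)ccc2cc(C)nc(C)c12 | target

**Step count**

Total: 10 steps. Longest linear sequence: 7 steps (steps 1, 2, 3, 4, 8, 9, 10). The indene branch (steps 5 to 7) joins at step 8.

**Steps most likely to fail**

Step 9. The carbene may be drained by reversible ylide formation at the isoquinoline nitrogen, or the indene double bond may migrate toward the methoxy carbon before cyclopropanation, which would put chlorine on C3'. The fallback expands the ring before the biaryl bond exists. It sets out from bromoindene 11: sodium trichloroacetate 15 in DME at 85 °C should give 1a-bromo-1,1-dichloro-5,6-dimethoxy-1,1a,6,6a-tetrahydrocyclopropa[a]indene F1, which opens and loses HCl to give 1-bromo-2-chloro-4,5-dimethoxynaphthalene F2. A Negishi coupling at the C–Br bond only, with arylzinc 13 made from 6 as in step 8 (Pd2(dba)3, SPhos, THF, 60 °C), then comes back to the route at 17.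

Step 8. Proton transfer from the acidic C1 methyl group of the isoquinoline to n-BuLi or to aryllithium 12 may compete with halogen–metal exchange and return debrominated material. The fallback uses no organolithium. It sets out from bromide 6: palladium-catalysed stannylation (Me3SnSnMe3, Pd(PPh3)4, PhMe, 110 °C) should give 8-methoxy-1,3-dimethyl-7-(trimethylstannyl)isoquinoline F3. A Stille coupling of F3 with bromoindene 11 under neutral conditions (Pd2(dba)3, AsPh3, CuI, DMF, 60 °C) comes back at 14.

Step 4. Cobalt-mediated oligomerisation of the terminal alkyne, or insertion in the reverse orientation, may outrun the desired annulation. The fallback forms the C–C and C–N bonds in separate, regiochemically fixed events. It sets out from ketone 2: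
- MeONH2·HCl and pyridine in EtOH should give (E)-1-(3-bromo-2-methoxyphenyl)ethanone O-methyl oxime F4.
- Oxime-ether-directed ortho-iodination with divalent palladium (Pd(OAc)2, N-iodosuccinimide, AcOH, 100 °C) should give (E)-1-(3-bromo-6-iodo-2-methoxyphenyl)ethanone O-methyl oxime F5.
- Sonogashira coupling with propyne 5 at the iodide only (PdCl2(PPh3)2, CuI, Et3N, rt) should give (E)-1-[3-bromo-2-methoxy-6-(prop-1-yn-1-yl)phenyl]ethanone O-methyl oxime F6.
- AgOTf/TfOH-catalysed 6-endo cyclisation of the oxime ether nitrogen onto the alkyne, with loss of the N-methoxy group as formaldehyde, comes back at 6.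

**Further compounds**

F1 | step 9 | 1a-bromo-1,1-dichloro-5,6-dimethoxy-1,1a,6,6a-tetrahydrocyclopropa[a]indene | COc1cccc2c1C(OC)C1C(Cl)(Cl)C21Br
F2 | step 9 | 1-bromo-2-chloro-4,5-dimethoxynaphthalene | COc1cc(Cl)c(Br)c2cccc(OC)c12
F3 | step 8 | 8-methoxy-1,3-dimethyl-7-(trimethylstannyl)isoquinoline | COc1c([Sn](C)(C)C)ccc2cc(C)nc(C)c12
F4 | step 4 | (E)-1-(3-bromo-2-methoxyphenyl)ethanone O-methyl oxime | C/C(=N\OC)c1cccc(Br)c1OC
F5 | step 4 | (E)-1-(3-bromo-6-iodo-2-methoxyphenyl)ethanone O-methyl oxime | C/C(=N\OC)c1c(I)ccc(Br)c1OC
F6 | step 4 | (E)-1-[3-bromo-2-methoxy-6-(prop-1-yn-1-yl)phenyl]ethanone O-methyl oxime | C/C(=N\OC)c1c(C#CC)ccc(Br)c1OC
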